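## Retrosynthetic overview

1. Both polyprenyl chains are finished in one operation: a double B-alkyl Suzuki–Miyaura coupling joins a C12 cyclopropane triene (C2 vinyl arm, C3 (E)-2-methylbutadienyl arm, silyl-protected CH2OH) to two equivalents of one C14 (1E,5E)-alkenyl iodide, followed by desilylation.
2. The triene comes from a cis-alkenyl cyclopropanecarboxylic acid (reduction, double oxidation, double Wittig). Its C3–alkenyl bond is made by a carboxylate-directed cyclopropane C–H alkenylation with a C4 (E)-iodoallyl pivalate.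
3. The cyclopropane, the only ring, is formed first in the core branch by Charette asymmetric Simmons–Smith cyclopropanation of (E)-4-silyloxy-2-methylbut-2-en-1-ol (from 3-methylbut-2-en-1-ol), then oxidised to the acid.
4. The C14 iodide is built from 5-bromo-2-methylpent-2-ene by acetylide alkylation and two zirconium-catalysed methylalumination–iodination rounds linked by a Negishi coupling with a silylbutynylzinc reagent (from but-3-yn-1-ol). The C4 iodide comes from prop-2-yn-1-ol.

Assumption: 5-bromo-2-methylpent-2-ene is taken as commercial, and the facial sense of the dioxaborolane in step 11 is assigned from the accepted model ((4R,5R)-ligand gives (1S,2S)-2-phenylcyclopropylmethanol from cinnamyl alcohol), to be confirmed on 21.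

Abbreviation: TBDPS = tert-butyldiphenylsilyl.

## Route

Step 1
Reactants: 1 but-3-yn-1-ol
Product: 3 4-(trimethylsilyl)but-3-yn-1-ol, via bis-silylated butynol 2 (not isolated)
Conditions: n-BuLi (2.1 equiv), THF, −78 °C; Me3SiCl (2.2 equiv), −78 °C to rt; then aq HCl (1 mol/L), rt
Reagents that add atoms: chlorotrimethylsilane, C[Si](C)(C)Cl
Why: Double deprotonation and C,O-bis-silylation followed by selective acid hydrolysis of the labile O–Si bond leaves the C-silylated alkyne (alkyne protection).

Step 2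
Reactants: 3 4-(trimethylsilyl)but-3-yn-1-ol
Product: 4 (4-iodobut-1-yn-1-yl)trimethylsilane
Conditions: I2, PPh3, imidazole, CH2Cl2, 0 °C to rt
Reagents that add atoms: iodine, [I][I]
Why: Appel-type iodination, SN2 displacement of the alkoxyphosphonium at an unhindered primary carbon.

Step 3
Reactants: 5 5-bromo-2-methylpent-2-ene
Product: 6 6-methylhept-5-en-1-yne
Conditions: LiC≡CH·H2NCH2CH2NH2 (1.5 equiv), DMSO, 0 °C to rt
Reagents that add atoms: lithium acetylide–ethylenediamine complex, [Li+].[C-]#C.NCCN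
Why: SN2 alkylation of lithium acetylide by a primary homoallylic bromide in a dipolar aprotic solvent.

Step 4
Reactants: 6 6-methylhept-5-en-1-yne
Product: 8 (1E)-1-iodo-2,6-dimethylhepta-1,5-diene, via alkenylalane 7 (not isolated)
Conditions: AlMe3 (2 equiv), Cp2ZrCl2 (0.25 equiv), CH2Cl2, 0 °C to rt; then I2 (1.2 equiv), THF, −30 to 0 °C
Reagents that add atoms: trimethylaluminium, C[Al](C)C; iodine, [I][I]
Why: Negishi zirconium-catalysed carboalumination adds Me–Al syn with aluminium on the terminal carbon, and iodinolysis with retention fixes the E trisubstituted alkene while the remote alkene is untouched.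

Step 5
Reactants: 4 (4-iodobut-1-yn-1-yl)trimethylsilane; 8 (1E)-1-iodo-2,6-dimethylhepta-1,5-diene
Product: 11 (5E)-6,10-dimethylundeca-5,9-dien-1-yne, via butynylzinc iodide 9 (not isolated), via silyl enyne 10 (not isolated)
Conditions: 4, Zn dust (activated by Me3SiCl and BrCH2CH2Br), THF, 40 °C; then 8, Pd(dppf)Cl2 (3 mol %), THF, rt; then K2CO3, MeOH, rt
Reagents that add atoms: none
Why: Zinc insertion then Negishi alkyl–alkenyl cross-coupling with retention of the E geometry, followed by methanolysis of the alkynyl C–Si bond.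

Step 6
Reactants: 11 (5E)-6,10-dimethylundeca-5,9-dien-1-yne
Product: 13 (1E,5E)-1-iodo-2,6,10-trimethylundeca-1,5,9-triene, via alkenylalane 12 (not isolated)
Conditions: AlMe3 (2 equiv), Cp2ZrCl2 (0.25 equiv), CH2Cl2, 0 °C to rt; then I2 (1.2 equiv), THF, −30 to 0 °C
Reagents that add atoms: trimethylaluminium, C[Al](C)C; iodine, [I][I]
Why: Second Negishi carboalumination–iodination, again syn and terminal-selective, gives the (1E) iodide without touching the two isolated trisubstituted alkenes.

Step 7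
Reactants: 14 prop-2-yn-1-ol
Product: 16 (2E)-3-iodo-2-methylprop-2-en-1-ol, via alkoxy alkenylalane 15 (not isolated)
Conditions: AlMe3 (3 equiv), Cp2ZrCl2 (0.25 equiv), CH2Cl2, 0 °C to rt; then I2, THF, −30 to 0 °C; aq Rochelle salt
Reagents that add atoms: trimethylaluminium, C[Al](C)C; iodine, [I][I]
Why: The same carboalumination–iodination on the in situ aluminium alkoxide of propargyl alcohol gives the E iodoalkenol (iodine cis to methyl).

Step 8
Reactants: 16 (2E)-3-iodo-2-methylprop-2-en-1-ol
Product: 17 (2E)-3-iodo-2-methylprop-2-en-1-yl 2,2-dimethylpropanoate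
Conditions: t-BuCOCl, pyridine, DMAP (cat.), CH2Cl2, 0 °C to rt
Reagents that add atoms: pivaloyl chloride, CC(C)(C)C(=O)Cl
Why: Acylation masks the allylic alcohol as a robust pivalate that cannot coordinate or be oxidised in the palladium step.

Step 9
Reactants: 18 3-methylbut-2-en-1-ol
Product: 19 tert-butyl[(3-methylbut-2-en-1-yl)oxy]diphenylsilane
Conditions: t-BuPh2SiCl, imidazole, DMF, rt
Reagents that add atoms: tert-butyl(chloro)diphenylsilane, CC(C)(C)[Si](Cl)(c1ccccc1)c1ccccc1
Why: Silylation of the primary alcohol; the bulky TBDPS ether is a poor donor and survives every later step until fluoride.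

Step 10
Reactants: 19 tert-butyl[(3-methylbut-2-en-1-yl)oxy]diphenylsilane
Product: 20 (2E)-4-[(tert-butyldiphenylsilyl)oxy]-2-methylbut-2-en-1-ol
Conditions: SeO2 (0.5 equiv), t-BuOOH (3 equiv), salicylic acid (0.1 equiv), CH2Cl2, rt
Reagents that add atoms: selenium dioxide (transfers the oxygen), O=[Se]=O; tert-butyl hydroperoxide (terminal oxidant), CC(C)(C)OO
Why: Riley allylic oxidation (ene reaction then [2,3]-sigmatropic shift) hydroxylates the (E)-methyl group of the trisubstituted alkene selectively.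

Step 11
Reactants: 20 (2E)-4-[(tert-butyldiphenylsilyl)oxy]-2-methylbut-2-en-1-ol
Product: 21 [(1R,2R)-2-{[(tert-butyldiphenylsilyl)oxy]methyl}-1-methylcyclopropyl]methanol
Conditions: Zn(CH2I)2·DME (from Et2Zn, CH2I2, DME; 2.2 equiv), (4S,5S)-2-butyl-N,N,N',N'-tetramethyl-1,3,2-dioxaborolane-4,5-dicarboxamide (1.2 equiv), CH2Cl2, −10 °C to rt
Reagents that add atoms: diiodomethane, [I]C[I]
Why: Charette asymmetric Simmons–Smith cyclopropanation, in which the allylic alkoxide binds the ligand boron and the amide-chelated zinc carbenoid delivers CH2 to one alkene face, setting both ring stereocentres (1R,2R) with the two CH2O groups trans by syn-stereospecific addition.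

Step 12
Reactants: 21 [(1R,2R)-2-{[(tert-butyldiphenylsilyl)oxy]methyl}-1-methylcyclopropyl]methanol
Product: 22 (1R,2R)-2-{[(tert-butyldiphenylsilyl)oxy]methyl}-1-methylcyclopropane-1-carboxylic acid
Conditions: TEMPO (0.2 equiv), PhI(OAc)2 (2.2 equiv), MeCN/H2O 1:1, rt
Reagents that add atoms: water, O
Why: Oxoammonium oxidation of the primary alcohol to the aldehyde and, through its hydrate, to the acid; the quaternary α-carbon cannot epimerise.

Step 13
Reactants: 22 (1R,2R)-2-{[(tert-butyldiphenylsilyl)oxy]methyl}-1-methylcyclopropane-1-carboxylic acid; 17 (2E)-3-iodo-2-methylprop-2-en-1-yl 2,2-dimethylpropanoate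
Product: 23 (1R,2R,3R)-2-{[(tert-butyldiphenylsilyl)oxy]methyl}-3-[(1E)-3-(2,2-dimethylpropanoyloxy)-2-methylprop-1-en-1-yl]-1-methylcyclopropane-1-carboxylic acid
Conditions: Pd(OAc)2 (10 mol %), N-acetylglycine (20 mol %), Ag2CO3 (1.0 equiv), 17 (3 equiv), (CF3)2CHOH, 60 °C, dark
Reagents that add atoms: none
Why: Proposed new method: carboxylate-directed cyclopropane C(sp3)–H alkenylation with an alkenyl iodide, in which the carboxylate of 22 binds divalent palladium, the N-acyl amino acid ligand acts as internal base for concerted metalation–deprotonation of the ring CH2 hydrogen cis to CO2H (the ring methine and the α-methyl C–H bonds are slower), the five-membered palladacycle adds 17 oxidatively to give tetravalent palladium, and C(sp3)–C(sp2) reductive elimination with retention at both carbons sets the third ring stereocentre cis to CO2H and keeps the E alkene while Ag2CO3 removes iodide; the closest known reaction types are free-acid-directed β-C–H arylation of cyclopropanecarboxylic acids with aryl iodides and aminoquinoline-amide-directed C(sp3)–H alkenylation with alkenyl iodides.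

Step 14
Reactants: 23 the cis-alkenyl acid pivalate
Product: 24 (2E)-3-[(1R,2R,3R)-3-{[(tert-butyldiphenylsilyl)oxy]methyl}-2-(hydroxymethyl)-2-methylcyclopropyl]-2-methylprop-2-en-1-ol
Conditions: LiAlH4 (3.5 equiv), THF, 0 °C to rt
Reagents that add atoms: none
Why: Hydride reduction converts the carboxylic acid into the primary alcohol and cleaves the pivalate in the same operation, with no stereocentre touched and the silyl ether intact.

Step 15
Reactants: 24 the diol
Product: 25 (1R,2R,3R)-2-{[(tert-butyldiphenylsilyl)oxy]methyl}-1-methyl-3-[(1E)-2-methyl-3-oxoprop-1-en-1-yl]cyclopropane-1-carbaldehyde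
Conditions: Dess–Martin periodinane (2.6 equiv), CH2Cl2, 0 °C to rt; used crude
Reagents that add atoms: none
Why: Dess–Martin oxidation of both primary alcohols; the cis formyl/alkenyl cyclopropane is held against retro-Claisen rearrangement by the methyl group cis to the ring on the alkene, as in cis-chrysanthemal, and has no enolisable stereocentre.

Step 16
Reactants: 25 the dialdehyde
Product: 26 tert-butyl({(1R,2R,3R)-2-ethenyl-2-methyl-3-[(1E)-2-methylbuta-1,3-dien-1-yl]cyclopropyl}methoxy)diphenylsilane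
Conditions: Ph3PCH3Br (3 equiv), KOt-Bu (2.8 equiv), THF, 0 °C; then 25, −78 to 0 °C
Reagents that add atoms: methyltriphenylphosphonium bromide, C[P+](c1ccccc1)(c1ccccc1)c1ccccc1.[Br-]
Why: Double Wittig methylenation turns the hindered aldehyde into the vinyl arm and the enal into the terminal diene by 1,2-addition, leaving the E trisubstituted alkene unchanged.

Step 17
Reactants: 26 the triene; 13 (1E,5E)-1-iodo-2,6,10-trimethylundeca-1,5,9-triene (2.2 equiv)
Product: 28 tert-butyl({(1R,2R,3R)-2-methyl-3-[(1E,5E,9E)-2,6,10,14-tetramethylpentadeca-1,5,9,13-tetraen-1-yl]-2-[(3E,7E)-4,8,12-trimethyltrideca-3,7,11-trien-1-yl]cyclopropyl}methoxy)diphenylsilane, via bis-borane 27 (not isolated)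
Conditions: 9-BBN dimer (1.15 equiv), THF, 0 °C to rt; then 13, Pd(dppf)Cl2 (10 mol %), AsPh3 (10 mol %), aq NaOH (3 mol/L), THF/DMF, rt
Reagents that add atoms: none
Why: 9-BBN adds anti-Markovnikov only to the two monosubstituted terminal alkenes (vinyl and diene terminus), and a double B-alkyl Suzuki–Miyaura coupling with 13, with retention of its E geometry, forms both CH2–CH= bonds and completes the C16 and C19 chains.

Step 18
Reactants: 28 the TBDPS ether of the target
Product: 29 {(1R,2R,3R)-2-methyl-3-[(1E,5E,9E)-2,6,10,14-tetramethylpentadeca-1,5,9,13-tetraen-1-yl]-2-[(3E,7E)-4,8,12-trimethyltrideca-3,7,11-trien-1-yl]cyclopropyl}methanol (prephytoene alcohol)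
Conditions: Bu4NF, THF, 0 °C to rt
Reagents that add atoms: none
Why: Fluoride-driven desilylation under non-acidic conditions frees the cyclopropylcarbinol without cationic ring opening or alkene isomerisation.

## Compound list

1 | but-3-yn-1-ol | C#CCCO | starting material
2 | trimethyl{[4-(trimethylsilyl)but-3-yn-1-yl]oxy}silane | C[Si](C)(C)C#CCCO[Si](C)(C)C | intermediate (not isolated)
3 | 4-(trimethylsilyl)but-3-yn-1-ol | C[Si](C)(C)C#CCCO | intermediate
4 | (4-iodobut-1-yn-1-yl)trimethylsilane | C[Si](C)(C)C#CCCI | intermediate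
5 | 5-bromo-2-methylpent-2-ene | CC(C)=CCCBr | starting material
6 | 6-methylhept-5-en-1-yne | CC(C)=CCCC#C | intermediate
7 | [(1E)-2,6-dimethylhepta-1,5-dien-1-yl]dimethylalumane | CC(C)=CCC/C(C)=C/[Al](C)C | intermediate (not isolated)
8 | (1E)-1-iodo-2,6-dimethylhepta-1,5-diene | CC(C)=CCC/C(C)=C/I | intermediate
9 | iodo[4-(trimethylsilyl)but-3-yn-1-yl]zinc | C[Si](C)(C)C#CCC[Zn]I | intermediate (not isolated)
10 | [(5E)-6,10-dimethylundeca-5,9-dien-1-yn-1-yl]trimethylsilane | CC(C)=CCC/C(C)=C/CCC#C[Si](C)(C)C | intermediate (not isolated)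
11 | (5E)-6,10-dimethylundeca-5,9-dien-1-yne | CC(C)=CCC/C(C)=C/CCC#C | intermediate
12 | dimethyl[(1E,5E)-2,6,10-trimethylundeca-1,5,9-trien-1-yl]alumane | CC(C)=CCC/C(C)=C/CC/C(C)=C/[Al](C)C | intermediate (not isolated)
13 | (1E,5E)-1-iodo-2,6,10-trimethylundeca-1,5,9-triene | CC(C)=CCC/C(C)=C/CC/C(C)=C/I | intermediate
14 | prop-2-yn-1-ol | C#CCO | starting material
15 | {[(2E)-3-(dimethylalumanyl)-2-methylprop-2-en-1-yl]oxy}dimethylalumane | C[Al](C)OC/C(C)=C/[Al](C)C | intermediate (not isolated)
16 | (2E)-3-iodo-2-methylprop-2-en-1-ol | OC/C(C)=C/I | intermediate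
17 | (2E)-3-iodo-2-methylprop-2-en-1-yl 2,2-dimethylpropanoate | CC(C)(C)C(=O)OC/C(C)=C/I | intermediate
18 | 3-methylbut-2-en-1-ol | CC(C)=CCO | starting material
19 | tert-butyl[(3-methylbut-2-en-1-yl)oxy]diphenylsilane | CC(C)=CCO[Si](c1ccccc1)(c1ccccc1)C(C)(C)C | intermediate
20 | (2E)-4-[(tert-butyldiphenylsilyl)oxy]-2-methylbut-2-en-1-ol | OC/C(C)=C/CO[Si](c1ccccc1)(c1ccccc1)C(C)(C)C | intermediate
21 | [(1R,2R)-2-{[(tert-butyldiphenylsilyl)oxy]methyl}-1-methylcyclopropyl]methanol | C1[C@@H](CO[Si](c2ccccc2)(c2ccccc2)C(C)(C)C)[C@]1(C)CO | intermediate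
22 | (1R,2R)-2-{[(tert-butyldiphenylsilyl)oxy]methyl}-1-methylcyclopropane-1-carboxylic acid | C1[C@@H](CO[Si](c2ccccc2)(c2ccccc2)C(C)(C)C)[C@]1(C)C(=O)O | intermediate
23 | (1R,2R,3R)-2-{[(tert-butyldiphenylsilyl)oxy]methyl}-3-[(1E)-3-(2,2-dimethylpropanoyloxy)-2-methylprop-1-en-1-yl]-1-methylcyclopropane-1-carboxylic acid (alkenyl cis to CO2H) | CC(C)(C)C(=O)OC/C(C)=C/[C@@H]1[C@@H](CO[Si](c2ccccc2)(c2ccccc2)C(C)(C)C)[C@]1(C)C(=O)O | intermediate
24 | (2E)-3-[(1R,2R,3R)-3-{[(tert-butyldiphenylsilyl)oxy]methyl}-2-(hydroxymethyl)-2-methylcyclopropyl]-2-methylprop-2-en-1-ol | OC/C(C)=C/[C@@H]1[C@@H](CO[Si](c2ccccc2)(c2ccccc2)C(C)(C)C)[C@]1(C)CO | intermediate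
25 | (1R,2R,3R)-2-{[(tert-butyldiphenylsilyl)oxy]methyl}-1-methyl-3-[(1E)-2-methyl-3-oxoprop-1-en-1-yl]cyclopropane-1-carbaldehyde | O=C/C(C)=C/[C@@H]1[C@@H](CO[Si](c2ccccc2)(c2ccccc2)C(C)(C)C)[C@]1(C)C=O | intermediate
26 | tert-butyl({(1R,2R,3R)-2-ethenyl-2-methyl-3-[(1E)-2-methylbuta-1,3-dien-1-yl]cyclopropyl}methoxy)diphenylsilane | C=C/C(C)=C/[C@@H]1[C@@H](CO[Si](c2ccccc2)(c2ccccc2)C(C)(C)C)[C@]1(C)C=C | intermediate
27 | bis(B-alkyl-9-borabicyclo[3.3.1]nonane) from anti-Markovnikov addition of 9-BBN to both terminal alkenes of 26 | C(C/C(C)=C/[C@@H]1[C@@H](CO[Si](c2ccccc2)(c2ccccc2)C(C)(C)C)[C@]1(C)CCB1C2CCCC1CCC2)B1C2CCCC1CCC2 | intermediate (not isolated)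
28 | tert-butyl({(1R,2R,3R)-2-methyl-3-[(1E,5E,9E)-2,6,10,14-tetramethylpentadeca-1,5,9,13-tetraen-1-yl]-2-[(3E,7E)-4,8,12-trimethyltrideca-3,7,11-trien-1-yl]cyclopropyl}methoxy)diphenylsilane | CC(C)=CCC/C(C)=C/CC/C(C)=C/CC/C(C)=C/[C@@H]1[C@@H](CO[Si](c2ccccc2)(c2ccccc2)C(C)(C)C)[C@]1(C)CC/C=C(\C)CC/C=C(\C)CCC=C(C)C | intermediate
29 | {(1R,2R,3R)-2-methyl-3-[(1E,5E,9E)-2,6,10,14-tetramethylpentadeca-1,5,9,13-tetraen-1-yl]-2-[(3E,7E)-4,8,12-trimethyltrideca-3,7,11-trien-1-yl]cyclopropyl}methanol | CC(C)=CCC/C(C)=C/CC/C(C)=C/CC/C(C)=C/[C@@H]1[C@@H](CO)[C@]1(C)CC/C=C(\C)CC/C=C(\C)CCC=C(C)C | target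

## Step count and risks

Total step count: 18.

Longest linear sequence: 10 steps (steps 9 to 18, from 3-methylbut-2-en-1-ol). The other branches are shorter: 8 steps from prop-2-yn-1-ol, 6 from 5-bromo-2-methylpent-2-ene, and 6 from but-3-yn-1-ol.

Steps most likely to fail:

Step 13 (the new C–H alkenylation). Possible failures are slow oxidative addition of the trisubstituted alkenyl iodide to the palladacycle, lactonisation of the cis-alkenyl acid, or reaction at the α-methyl group. The fallback uses known chemistry and replaces C–H activation by a cyclopropylboron cross-coupling. It sets out from 20. Enantioselective zinco-cyclopropanation with the gem-dizinc carbenoid made from EtZnI and CHI3, in the presence of the same (4S,5S)-dioxaborolane in CH2Cl2, gives the cyclopropylzinc species F4, whose carbon–zinc bond is held cis to the CH2O arm by the zinc alkoxide. Boron–zinc exchange with the ligand in the flask gives the cyclic butylborinate F5. Suzuki–Miyaura coupling of F5 with 17 (Pd(PPh3)4, aq KOH, THF, 65 °C, retention at the cyclopropyl carbon) gives the hydroxymethyl pivalate F6. LiAlH4 in THF removes the pivaloyl group and the route is rejoined at 24.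

Step 17 (double hydroboration and double Suzuki coupling). Possible failures are incomplete regiocontrol at the diene terminus and an incomplete second coupling. The fallback changes the coupling partner from boron to zinc and adds a purifiable intermediate. It sets out from 26. Hydroboration with 9-BBN as before, then oxidation with NaOH and H2O2, gives the bis-homologated diol F7, which is purified from any regioisomer. PPh3, I2 and imidazole give the diiodide F8. Zn dust with LiCl in THF gives the bis(iodozinc) reagent F9. A double Negishi coupling with 13 (Pd(dppf)Cl2, THF/DMF, rt) rejoins the route at 28.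

Step 11 (asymmetric cyclopropanation). The enantiomeric excess on this 2-methyl-substituted allylic alcohol may fall short of what a single enantiomer needs, and the step fixes the absolute configuration of the whole molecule. The fallback replaces asymmetric induction by resolution. It sets out from 20. Furukawa cyclopropanation (Et2Zn, CH2I2, CH2Cl2, 0 °C) gives the racemic trans cyclopropylmethanol F1. TEMPO and PhI(OAc)2 in aqueous MeCN give the racemic acid F2. Crystallisation with 1-phenylethylamine (enantiomer chosen so that the salt of the required acid is the less soluble one) gives the diastereomerically pure ammonium salt F3 of the (1R,2R)-acid. Aqueous KHSO4 frees the acid and the route is rejoined at 22.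

## Further compounds

F1 | step 11 | racemic trans-[2-{[(tert-butyldiphenylsilyl)oxy]methyl}-1-methylcyclopropyl]methanol (1:1 mixture of 21 and its enantiomer) | C1[C@@H](CO[Si](c2ccccc2)(c2ccccc2)C(C)(C)C)[C@]1(C)CO.C1[C@H](CO[Si](c2ccccc2)(c2ccccc2)C(C)(C)C)[C@@]1(C)CO
F2 | step 11 | racemic trans-2-{[(tert-butyldiphenylsilyl)oxy]methyl}-1-methylcyclopropane-1-carboxylic acid (1:1 mixture of 22 and its enantiomer) | C1[C@@H](CO[Si](c2ccccc2)(c2ccccc2)C(C)(C)C)[C@]1(C)C(=O)O.C1[C@H](CO[Si](c2ccccc2)(c2ccccc2)C(C)(C)C)[C@@]1(C)C(=O)O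
F3 | step 11 | 1-phenylethylammonium (1R,2R)-2-{[(tert-butyldiphenylsilyl)oxy]methyl}-1-methylcyclopropane-1-carboxylate (configuration of the amine not encoded in the SMILES) | C1[C@@H](CO[Si](c2ccccc2)(c2ccccc2)C(C)(C)C)[C@]1(C)C(=O)[O-].CC([NH3+])c1ccccc1
F4 | step 13 | cyclopropylzinc iodide from 20, zinc on the ring carbon cis to the CH2O–ZnI arm | I[Zn][C@@H]1[C@@H](CO[Si](c2ccccc2)(c2ccccc2)C(C)(C)C)[C@]1(C)CO[Zn]I
F5 | step 13 | cyclic butylborinate (2-butyl-3-oxa-2-borabicyclo[3.1.0]hexane bearing the 5-methyl and 6-silyloxymethyl groups, boron cis to the CH2O arm) | CCCCB1[C@@H]2[C@@H](CO[Si](c3ccccc3)(c3ccccc3)C(C)(C)C)[C@]2(C)CO1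
F6 | step 13 | (2E)-3-[(1R,2R,3R)-3-{[(tert-butyldiphenylsilyl)oxy]methyl}-2-(hydroxymethyl)-2-methylcyclopropyl]-2-methylprop-2-en-1-yl 2,2-dimethylpropanoate | CC(C)(C)C(=O)OC/C(C)=C/[C@@H]1[C@@H](CO[Si](c2ccccc2)(c2ccccc2)C(C)(C)C)[C@]1(C)CO
F7 | step 17 | (3E)-4-[(1R,2R,3R)-3-{[(tert-butyldiphenylsilyl)oxy]methyl}-2-(2-hydroxyethyl)-2-methylcyclopropyl]-3-methylbut-3-en-1-ol | OCC/C(C)=C/[C@@H]1[C@@H](CO[Si](c2ccccc2)(c2ccccc2)C(C)(C)C)[C@]1(C)CCO
F8 | step 17 | tert-butyl({(1R,2R,3R)-2-(2-iodoethyl)-3-[(1E)-4-iodo-2-methylbut-1-en-1-yl]-2-methylcyclopropyl}methoxy)diphenylsilane | ICC/C(C)=C/[C@@H]1[C@@H](CO[Si](c2ccccc2)(c2ccccc2)C(C)(C)C)[C@]1(C)CCI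
F9 | step 17 | bis(iodozinc) reagent from F8 (both C–I bonds replaced by C–ZnI) | I[Zn]CC/C(C)=C/[C@@H]1[C@@H](CO[Si](c2ccccc2)(c2ccccc2)C(C)(C)C)[C@]1(C)CC[Zn]I
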